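**Plan**

- Retrosynthesis: the two O–benzyl bonds are cut first. Ring A, the trisubstituted resorcinol monomethyl ether, is then taken back to its dihydro form, a 3-methoxycyclohex-2-en-1-one, whose C1 ketone is the future OH and whose C3 enol ether is the future OMe.
- At this oxidation level the bond between the 4-oxybenzyl CH2 and ring carbon C6 is cut (enolate plus benzylic bromide). The enabling feature is that C6, the CH2 between the C1 carbonyl and C5 (which carries the arylethyl chain), is the only kinetically acidic position of that ring. In the arene the same carbon would compete with two other activated CH positions.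
- The six-membered ring is opened at the two C–C bonds of a malonate Michael/Claisen annulation, the enone at its C=C bond (Wittig) and the aldehyde at its aryl–CH2 bond (Heck).
- Forward: chain (steps 1–2), ring A as a cyclohexane-1,3-dione (step 3), enol ether (4), C-benzylation (5), selenenylation and oxidative aromatisation (6–7), debenzylation (8). The two outer benzene rings are bought.
- Stereochemistry: the target has no stereocentre. C5 and C6 of the ring intermediates are racemic (trans in 14) and both disappear on aromatisation.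

Key step: step 5

Remark: racemic intermediates are used throughout; where a SMILES carries stereodescriptors it shows one enantiomer of the racemate.

**Step 1**
Reactants: 1 1-(benzyloxy)-2-iodobenzene; 2 prop-2-en-1-ol (allyl alcohol)
Product: 3 3-[2-(benzyloxy)phenyl]propanal
Conditions: Pd(OAc)2 (cat.), n-Bu4NCl, NaHCO3, DMF, 45 °C
Reagents that add atoms: none
Why: Heck reaction under Jeffery conditions, in which the aryl group adds to the terminal alkene carbon and β-hydride elimination toward the carbinol carbon gives the enol and hence the saturated aldehyde, the aryl benzyl ether being inert.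

**Step 2**
Reactants: 3 3-[2-(benzyloxy)phenyl]propanal; 4 1-(triphenyl-λ5-phosphanylidene)propan-2-one
Product: 5 (3E)-6-[2-(benzyloxy)phenyl]hex-3-en-2-one
Conditions: CH2Cl2, rt
Reagents that add atoms: none
Why: Wittig olefination of an aliphatic aldehyde with a stabilised acyl ylide, which should give the E-enone.

**Step 3**
Reactants: 5 (3E)-6-[2-(benzyloxy)phenyl]hex-3-en-2-one; 6 diethyl malonate
Product: 10 5-{2-[2-(benzyloxy)phenyl]ethyl}cyclohexane-1,3-dione, via Michael adduct 7 (not isolated), via cyclic keto ester 8 (not isolated), via keto acid 9 (not isolated)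
Conditions: NaOEt, EtOH, reflux; aq. NaOH, reflux; aq. HCl, 80 °C
Reagents that add atoms: none
Why: Michael addition of malonate to the enone, Claisen (Dieckmann-type) ring closure of the methyl ketone enolate onto one ester, saponification and decarboxylation of the β-keto acid, the classical route to 5-substituted cyclohexane-1,3-diones, which aryl benzyl ethers should tolerate.

**Step 4**
Reactants: 10 5-{2-[2-(benzyloxy)phenyl]ethyl}cyclohexane-1,3-dione
Product: 11 (±)-5-{2-[2-(benzyloxy)phenyl]ethyl}-3-methoxycyclohex-2-en-1-one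
Conditions: MeOH, TsOH·H2O (cat.), 3 Å MS, reflux
Reagents that add atoms: methanol, CO
Why: Acid-catalysed enol etherification of a 1,3-dione (vinylogous ester formation); the two carbonyl groups of 10 are equivalent by symmetry, so only one constitutional isomer can form.

**Step 5**
Reactants: 11 (±)-5-{2-[2-(benzyloxy)phenyl]ethyl}-3-methoxycyclohex-2-en-1-one; 12 1-(benzyloxy)-4-(bromomethyl)benzene
Product: 14 (5RS,6SR)-6-[4-(benzyloxy)benzyl]-5-{2-[2-(benzyloxy)phenyl]ethyl}-3-methoxycyclohex-2-en-1-one (trans), via lithium dienolate 13 (not isolated)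
Conditions: LDA, THF, −78 °C; 12, DMPU, −78 → 0 °C
Reagents that add atoms: none
Why: LDA removes the kinetically most accessible α'-proton at C6 of the vinylogous ester at −78 °C to give the cross-conjugated lithium dienolate 13 (γ-deprotonation at C4 is the thermodynamic, not the kinetic, pathway), and 13 displaces bromide from the benzylic bromide 12 in an SN2 reaction. The closest known reaction type is the Stork–Danheiser α'-alkylation of 3-alkoxycyclohex-2-enones with activated halides. No ring is closed. The new stereocentre C6 should be set trans to the C5 side chain by approach of 12 to the enolate face anti to that chain (substrate control), which is of no consequence because C5 and C6 both become sp2 on aromatisation. The selectivity needed is constitutional, C-benzylation at C6 and not at C2, C4 or oxygen and one benzyl group only; the first is secured by the position of the kinetic enolate between C1=O and C5, the second by low temperature, a slight excess of base and the greater hindrance of the tertiary C6–H of 14. The same event fixes which oxygen of ring A ends as OH (the C1 carbonyl) and which as OMe (the C3 enol ether).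

**Step 6**
Reactants: 14 (5RS,6SR)-6-[4-(benzyloxy)benzyl]-5-{2-[2-(benzyloxy)phenyl]ethyl}-3-methoxycyclohex-2-en-1-one
Product: 16 (5RS,6SR)-6-[4-(benzyloxy)benzyl]-5-{2-[2-(benzyloxy)phenyl]ethyl}-3-methoxy-6-(phenylselanyl)cyclohex-2-en-1-one, via lithium enolate 15 (not isolated)
Conditions: LDA, THF, −78 °C; PhSeBr, −78 °C
Reagents that add atoms: benzeneselenenyl bromide, Br[Se]c1ccccc1
Why: The pseudoaxial tertiary C6–H of 14 is still the kinetic site for LDA, and the tetrasubstituted enolate 15 should be selenenylated on carbon (Reich α-selenenylation of a ketone enolate), selenium entering anti to the C5 chain and therefore cis to H-5.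

**Step 7**
Reactants: 16 (5RS,6SR)-6-[4-(benzyloxy)benzyl]-5-{2-[2-(benzyloxy)phenyl]ethyl}-3-methoxy-6-(phenylselanyl)cyclohex-2-en-1-one
Product: 19 2-[4-(benzyloxy)benzyl]-3-{2-[2-(benzyloxy)phenyl]ethyl}-5-methoxyphenol, via selenoxide 17 (not isolated), via cyclohexa-2,5-dienone 18 (not isolated)
Conditions: mCPBA (1.05 equiv), CH2Cl2, −78 °C; pyridine, −78 °C → rt
Reagents that add atoms: none
Why: Selenium is oxidised chemoselectively at −78 °C, the selenoxide 17 should undergo syn-elimination with the cis H-5 on warming (selenoxide elimination), and the 4H-cyclohexa-2,5-dienone 18 so formed is the keto tautomer of the phenol and enolises at once, one equivalent of peracid at low temperature sparing the electron-rich phenol.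

**Step 8**
Reactants: 19 2-[4-(benzyloxy)benzyl]-3-{2-[2-(benzyloxy)phenyl]ethyl}-5-methoxyphenol
Product: 20 2-(4-hydroxybenzyl)-3-[2-(2-hydroxyphenyl)ethyl]-5-methoxyphenol (CNP0260198.0)
Conditions: H2 (1 atm), 10% Pd/C, EtOAc–MeOH, rt
Reagents that add atoms: none
Why: Hydrogenolysis of both aryl benzyl ethers over palladium, with the methyl ether and the diarylmethane and bibenzyl C–C bonds inert, 19 being freed of selenium traces by chromatography beforehand so that the catalyst is not poisoned.

**Compound list**

1 | 1-(benzyloxy)-2-iodobenzene | Ic1ccccc1OCc1ccccc1 | starting material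
2 | prop-2-en-1-ol (allyl alcohol) | C=CCO | starting material
3 | 3-[2-(benzyloxy)phenyl]propanal | O=CCCc1ccccc1OCc1ccccc1 | intermediate
4 | 1-(triphenyl-λ5-phosphanylidene)propan-2-one | CC(=O)C=P(c1ccccc1)(c1ccccc1)c1ccccc1 | starting material
5 | (3E)-6-[2-(benzyloxy)phenyl]hex-3-en-2-one | CC(=O)/C=C/CCc1ccccc1OCc1ccccc1 | intermediate
6 | diethyl malonate | CCOC(=O)CC(=O)OCC | starting material
7 | diethyl 2-{1-[2-(benzyloxy)phenyl]-5-oxohexan-3-yl}propanedioate (Michael adduct, racemic) | CCOC(=O)C(C(=O)OCC)C(CC(C)=O)CCc1ccccc1OCc1ccccc1 | intermediate (not isolated)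
8 | ethyl 6-{2-[2-(benzyloxy)phenyl]ethyl}-2,4-dioxocyclohexane-1-carboxylate (present as its sodium enolate, mixture of stereoisomers) | CCOC(=O)C1C(=O)CC(=O)CC1CCc1ccccc1OCc1ccccc1 | intermediate (not isolated)
9 | 6-{2-[2-(benzyloxy)phenyl]ethyl}-2,4-dioxocyclohexane-1-carboxylic acid (mixture of stereoisomers) | OC(=O)C1C(=O)CC(=O)CC1CCc1ccccc1OCc1ccccc1 | intermediate (not isolated)
10 | 5-{2-[2-(benzyloxy)phenyl]ethyl}cyclohexane-1,3-dione (achiral) | O=C1CC(=O)CC(CCc2ccccc2OCc2ccccc2)C1 | intermediate
11 | (±)-5-{2-[2-(benzyloxy)phenyl]ethyl}-3-methoxycyclohex-2-en-1-one | COC1=CC(=O)CC(CCc2ccccc2OCc2ccccc2)C1 | intermediate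
12 | 1-(benzyloxy)-4-(bromomethyl)benzene (4-benzyloxybenzyl bromide) | BrCc1ccc(OCc2ccccc2)cc1 | starting material
13 | lithium 5-{2-[2-(benzyloxy)phenyl]ethyl}-3-methoxycyclohexa-1,3-dien-1-olate (cross-conjugated C1=C6 dienolate of 11, racemic) | [Li]OC1=CC(CCc2ccccc2OCc2ccccc2)CC(OC)=C1 | intermediate (not isolated)
14 | (5RS,6SR)-6-[4-(benzyloxy)benzyl]-5-{2-[2-(benzyloxy)phenyl]ethyl}-3-methoxycyclohex-2-en-1-one (trans, racemic) | COC1=CC(=O)[C@@H](Cc2ccc(OCc3ccccc3)cc2)[C@H](CCc2ccccc2OCc2ccccc2)C1 | intermediate
15 | lithium 6-[4-(benzyloxy)benzyl]-5-{2-[2-(benzyloxy)phenyl]ethyl}-3-methoxycyclohexa-1,3-dien-1-olate (C1=C6 enolate of 14, racemic) | [Li]OC1=C(Cc2ccc(OCc3ccccc3)cc2)C(CCc2ccccc2OCc2ccccc2)CC(OC)=C1 | intermediate (not isolated)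
16 | (5RS,6SR)-6-[4-(benzyloxy)benzyl]-5-{2-[2-(benzyloxy)phenyl]ethyl}-3-methoxy-6-(phenylselanyl)cyclohex-2-en-1-one (PhSe trans to the C5 chain, expected major diastereomer, racemic) | COC1=CC(=O)[C@]([Se]c2ccccc2)(Cc2ccc(OCc3ccccc3)cc2)[C@H](CCc2ccccc2OCc2ccccc2)C1 | intermediate
17 | selenoxide of 16, 6-(benzeneseleninyl) compound (mixture at selenium, racemic) | COC1=CC(=O)[C@]([Se](=O)c2ccccc2)(Cc2ccc(OCc3ccccc3)cc2)[C@H](CCc2ccccc2OCc2ccccc2)C1 | intermediate (not isolated)
18 | 2-[4-(benzyloxy)benzyl]-3-{2-[2-(benzyloxy)phenyl]ethyl}-5-methoxycyclohexa-2,5-dien-1-one | COC1=CC(=O)C(Cc2ccc(OCc3ccccc3)cc2)=C(CCc2ccccc2OCc2ccccc2)C1 | intermediate (not isolated)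
19 | 2-[4-(benzyloxy)benzyl]-3-{2-[2-(benzyloxy)phenyl]ethyl}-5-methoxyphenol | COc1cc(O)c(Cc2ccc(OCc3ccccc3)cc2)c(CCc2ccccc2OCc2ccccc2)c1 | intermediate
20 | 2-(4-hydroxybenzyl)-3-[2-(2-hydroxyphenyl)ethyl]-5-methoxyphenol (CNP0260198.0) | COc1cc(O)c(Cc2ccc(O)cc2)c(CCc2ccccc2O)c1 | target

**Totals**

Total step count: 8. Longest linear sequence: 8 steps (1 → 20); compounds 2, 4, 6 and 12 are bought and enter directly.

**Steps most likely to fail**

1. Step 5. What may go wrong: equilibration of the kinetic enolate (proton transfer between 13 and 14) leading to a second benzylation or to reaction at C4, and slow substitution next to the branched C5. Fallback (sets out from 11, comes back at 19, steps 6 and 7 then being unnecessary): enolate 13 is added to commercial 4-(benzyloxy)benzaldehyde at −78 °C to give the aldol adduct 5-{2-[2-(benzyloxy)phenyl]ethyl}-6-{[4-(benzyloxy)phenyl](hydroxy)methyl}-3-methoxycyclohex-2-en-1-one F1. This is dehydrated with catalytic TsOH in toluene over molecular sieves to the arylidene dienone (6E)-6-[4-(benzyloxy)benzylidene]-5-{2-[2-(benzyloxy)phenyl]ethyl}-3-methoxycyclohex-2-en-1-one F2. Catalytic RhCl3·3H2O in refluxing EtOH should then move the exocyclic double bond into the ring by hydride addition–elimination (isoaromatisation), giving 18 and hence 19 without any oxidant.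

2. Step 6. What may go wrong: sluggish deprotonation of the hindered tertiary C6–H, with return of 14 or selenenylation elsewhere.

3. Step 7. What may go wrong: syn-elimination toward the benzylic CH2 instead of H-5, which gives an exocyclic double bond that does not tautomerise by itself, and oxidation of the electron-rich phenol by selenium(IV) or peracid. Fallback (sets out from 14, comes back at 19): enolate 15 is trapped with TMSCl to give the silyl dienol ether {6-[4-(benzyloxy)benzyl]-5-{2-[2-(benzyloxy)phenyl]ethyl}-3-methoxycyclohexa-1,3-dien-1-yl}oxy(trimethyl)silane F3. This is oxidised with Pd(OAc)2 in MeCN (Saegusa–Ito), where β-hydride elimination from the palladium enolate gives 18 and hence 19. A double bond formed outside the ring should be moved into it by re-addition of the palladium hydride, and no selenium or peracid is involved.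

**Further compounds**

F1 | step 5 | 5-{2-[2-(benzyloxy)phenyl]ethyl}-6-{[4-(benzyloxy)phenyl](hydroxy)methyl}-3-methoxycyclohex-2-en-1-one (mixture of diastereomers) | COC1=CC(=O)C(C(O)c2ccc(OCc3ccccc3)cc2)C(CCc2ccccc2OCc2ccccc2)C1
F2 | step 5 | (6E)-6-[4-(benzyloxy)benzylidene]-5-{2-[2-(benzyloxy)phenyl]ethyl}-3-methoxycyclohex-2-en-1-one (racemic) | COC1=CC(=O)/C(=C/c2ccc(OCc3ccccc3)cc2)C(CCc2ccccc2OCc2ccccc2)C1
F3 | step 7 | {6-[4-(benzyloxy)benzyl]-5-{2-[2-(benzyloxy)phenyl]ethyl}-3-methoxycyclohexa-1,3-dien-1-yl}oxy(trimethyl)silane (racemic) | C[Si](C)(C)OC1=C(Cc2ccc(OCc3ccccc3)cc2)C(CCc2ccccc2OCc2ccccc2)CC(OC)=C1
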